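**Retrosynthetic overview**

1. The target comes from a Boc-amino aryl methyl ketone (acid removes Boc and MOM and closes the imine), that from MeMgBr opening of an N-Boc dihydroisoquinolinone, and that from lactamisation of a 6-(2-aminopropyl)benzoate; the nitrogen ring is closed last on a finished ring A.
2. Feature used: ring A (C4a, C5, C6, C7, C8, C8a) is pentasubstituted and C5 is its only C–H. C7 (naphthyl), C8 (OMe), C8a (the later C1 carbon, as CO2Me) and C4a (the C4–C3 chain) are C3, C4, C5 and C6 of a 2-pyrone; C5–H and C6–OMe are the two carbons of 1,1-dimethoxyethene (cycloaddition, then loss of CO2 and MeOH).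
3. The pyrone comes from Suzuki–Miyaura coupling of a 3-bromo-4-methoxy-2-pyrone-5-carboxylate with a 2-naphthyl boronate; the pyrone core comes from C-acylation of dimethyl 3-oxopentanedioate with (S)-3-(Cbz-amino)butanoic acid, which supplies the only stereocentre (C3).
4. The naphthalene comes from anionic annulation of an ortho-allyl benzamide (the amide carbon becomes C1′–OH, peri to OMe), followed by MOM-directed lithiation at C2′.
5. Ring order: second naphthalene ring, 2-pyrone, ring A (key step), nitrogen ring.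

Key step: step 10

Assumption: the C7–C2′ biaryl axis carries no descriptor in the target, so axial configuration is not controlled; biaryl intermediates may be mixtures of interconverting rotamers. Cbz = benzyloxycarbonyl.

**Route**

Step 1
Reactants: 1 2-methoxy-4-methylbenzoic acid
Product: 3 N,N-diethyl-2-methoxy-4-methylbenzamide, via acid chloride 2 (not isolated)
Conditions: (COCl)2, DMF (cat.), CH2Cl2, 0 °C → rt; then Et2NH, Et3N, CH2Cl2, 0 °C
Reagents that add atoms: diethylamine CCNCC
Why: Acyl chloride formation and amidation (nucleophilic acyl substitution) install the diethylamide, which later serves as ortho-metalation director and as the internal electrophile of the annulation.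

Step 2
Reactants: 3 N,N-diethyl-2-methoxy-4-methylbenzamide; 4 allyl bromide
Product: 7 2-allyl-N,N-diethyl-6-methoxy-4-methylbenzamide, via aryllithium 5 (not isolated), via arylmagnesium bromide 6 (not isolated)
Conditions: s-BuLi, TMEDA, THF, −78 °C; MgBr2·OEt2, −78 → 0 °C; allyl bromide, rt
Reagents that add atoms: none
Why: Directed ortho metalation places lithium at C6, the only free position ortho to the strongly directing CONEt2 group, and transmetalation to the less basic arylmagnesium bromide allows allylation without deprotonation of the doubly activated CH2 of the product.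

Step 3
Reactants: 7 2-allyl-N,N-diethyl-6-methoxy-4-methylbenzamide
Product: 8 8-methoxy-6-methylnaphthalen-1-ol
Conditions: LiN(iPr)2 (2.5 equiv), THF, −78 °C → rt
Reagents that add atoms: none
Why: Anionic benzamide annulation, in which deprotonation of the benzylic and allylic CH2 gives an allyl anion whose terminal carbon attacks the amide carbonyl (6-membered ring closure), diethylamide is expelled and the dienone tautomerises to the naphtholate, so that the former amide carbon becomes C1–OH peri to the methoxy group by construction.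

Step 4
Reactants: 8 8-methoxy-6-methylnaphthalen-1-ol
Product: 9 8-methoxy-1-(methoxymethoxy)-6-methylnaphthalene
Conditions: NaH, MOMCl, DMF, 0 °C → rt
Reagents that add atoms: chloromethyl methyl ether COCCl
Why: Williamson-type O-alkylation of the naphtholate gives an acetal ether that directs the next lithiation, should tolerate base, palladium catalysis, heat, hydrogenation and Grignard reagent, and leaves in the final acid step.

Step 5
Reactants: 9 8-methoxy-1-(methoxymethoxy)-6-methylnaphthalene
Product: 11 2-[8-methoxy-1-(methoxymethoxy)-6-methylnaphthalen-2-yl]-4,4,5,5-tetramethyl-1,3,2-dioxaborolane, via 2-lithionaphthalene 10 (not isolated)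
Conditions: n-BuLi, TMEDA, Et2O, 0 °C; then iPrOBpin, −78 °C → rt
Reagents that add atoms: 2-isopropoxy-4,4,5,5-tetramethyl-1,3,2-dioxaborolane CC(C)OB1OC(C)(C)C(C)(C)O1
Why: Directed ortho metalation by the OCH2OMe group lithiates C2 (C7, ortho to the weaker OMe director, is flanked by the methyl group), and the aryllithium is trapped by borate formation and isopropoxide loss to give the pinacol boronate.

Step 6
Reactants: 12 (S)-3-(Cbz-amino)butanoic acid; 13 dimethyl 3-oxopentanedioate
Product: 16 methyl 6-[(S)-2-(Cbz-amino)propyl]-4-hydroxy-2-oxo-2H-pyran-5-carboxylate, via acyl imidazolide 14 (not isolated), via triketo diester 15 (not isolated)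
Conditions: CDI, THF, rt; then 13, MgCl2, Et3N, MeCN, rt; then DBU, toluene, 80 °C
Reagents that add atoms: none
Why: The acid is activated as its acyl imidazolide and C-acylates the chelated magnesium enolate of 13 (Claisen-type acylation of a 1,3-dicarbonyl), after which DBU-promoted 6-exo-trig lactonisation of the enol oxygen onto the distal ester closes the 4-hydroxy-2-pyrone; the stereocentre is not enolisable and is carried over from 12.

Step 7
Reactants: 16 methyl 6-[(S)-2-(Cbz-amino)propyl]-4-hydroxy-2-oxo-2H-pyran-5-carboxylate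
Product: 17 methyl 6-[(S)-2-(Cbz-amino)propyl]-4-methoxy-2-oxo-2H-pyran-5-carboxylate
Conditions: Me2SO4, K2CO3, acetone, rt → 50 °C
Reagents that add atoms: dimethyl sulfate COS(=O)(=O)OC
Why: O-Alkylation of the acidic vinylogous acid with dimethyl sulfate under K2CO3 should give the 4-methoxy-2-pyrone, and the carbamate N–H is too weakly acidic to be methylated under these conditions.

Step 8
Reactants: 17 methyl 6-[(S)-2-(Cbz-amino)propyl]-4-methoxy-2-oxo-2H-pyran-5-carboxylate
Product: 18 methyl 3-bromo-6-[(S)-2-(Cbz-amino)propyl]-4-methoxy-2-oxo-2H-pyran-5-carboxylate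
Conditions: NBS, MeCN, rt, dark
Reagents that add atoms: N-bromosuccinimide O=C1CCC(=O)N1Br
Why: Electrophilic bromination occurs at C3, the only unsubstituted ring carbon and the nucleophilic β-carbon of the 4-methoxy enol ether.

Step 9
Reactants: 18 methyl 3-bromo-6-[(S)-2-(Cbz-amino)propyl]-4-methoxy-2-oxo-2H-pyran-5-carboxylate; 11 2-[8-methoxy-1-(methoxymethoxy)-6-methylnaphthalen-2-yl]-4,4,5,5-tetramethyl-1,3,2-dioxaborolane
Product: 19 methyl 6-[(S)-2-(Cbz-amino)propyl]-4-methoxy-3-[8-methoxy-1-(methoxymethoxy)-6-methylnaphthalen-2-yl]-2-oxo-2H-pyran-5-carboxylate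
Conditions: Pd(OAc)2, SPhos, K3PO4, toluene/H2O (10:1), 80 °C
Reagents that add atoms: none
Why: Suzuki–Miyaura coupling, with oxidative addition of zerovalent palladium into the C3–Br bond and the bulky electron-rich SPhos ligand promoting transmetalation and reductive elimination to the tri-ortho-substituted aryl–pyrone bond under mildly basic conditions that should spare lactone, ester and carbamate.

Step 10
Reactants: 19 methyl 6-[(S)-2-(Cbz-amino)propyl]-4-methoxy-3-[8-methoxy-1-(methoxymethoxy)-6-methylnaphthalen-2-yl]-2-oxo-2H-pyran-5-carboxylate; 20 1,1-dimethoxyethene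
Product: 23 methyl 6-[(S)-2-(Cbz-amino)propyl]-2,4-dimethoxy-3-[8-methoxy-1-(methoxymethoxy)-6-methylnaphthalen-2-yl]benzoate, via bridged bicyclic lactone 21 (not isolated), via dimethoxycyclohexadiene 22 (not isolated)
Conditions: 1,1-dimethoxyethene (10 equiv), toluene, sealed tube, 140 °C
Reagents that add atoms: none
Why: This is an inverse-electron-demand Diels–Alder reaction of an electron-poor 2-pyrone with a ketene acetal, the known benzannulation of 2-pyrone-5-carboxylates: the nucleophilic CH2 of 20 bonds first to pyrone C6 (β-carbon of the C5 acrylate and vinylogous terminus of the lactone carbonyl) and the acetal carbon then closes on C3 in an asynchronous [4+2] to give bridged lactone 21. Retro-[4+2] loss of CO2 gives the 4,4-dimethoxycyclohexadiene 22, and 1,2-elimination of methanol across CH2–C(OMe)2 aromatises it. Ring A is closed by the cycloaddition itself, both new bonds (C4a–C5 and C6–C7 in isoquinoline numbering) forming in one six-membered transition state, suprafacial on diene and dienophile; no new stereocentre survives, since the bridgehead centres of 21 are destroyed on aromatisation and the side-chain centre lies outside the reacting array. The selectivity needed is regiochemical: the new C–OMe must end up next to the naphthyl-bearing carbon and the new C–H next to the side-chain carbon, which the C5 ester (making C6 the most electrophilic diene terminus) and the polarity of the ketene acetal secure. The donor 4-OMe and the C3 aryl group make the diene sluggish, hence excess 20 and 140 °C in a closed vessel; Cbz, MOM and the esters should be inert under these neutral conditions.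

Step 11
Reactants: 23 methyl 6-[(S)-2-(Cbz-amino)propyl]-2,4-dimethoxy-3-[8-methoxy-1-(methoxymethoxy)-6-methylnaphthalen-2-yl]benzoate
Product: 25 (S)-6,8-dimethoxy-7-[8-methoxy-1-(methoxymethoxy)-6-methylnaphthalen-2-yl]-3-methyl-3,4-dihydroisoquinolin-1(2H)-one, via free amine 24 (not isolated)
Conditions: H2 (1 atm), 10% Pd/C (palladium on carbon), MeOH, rt; then K2CO3, MeOH, 60 °C
Reagents that add atoms: none
Why: Hydrogenolysis of the benzyl carbamate and spontaneous decarboxylation free the primary amine, which undergoes base-assisted intramolecular aminolysis of the neighbouring methyl ester (6-exo-trig lactamisation), while MOM ether, methyl ethers and the stereocentre are untouched.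

Step 12
Reactants: 25 (S)-6,8-dimethoxy-7-[8-methoxy-1-(methoxymethoxy)-6-methylnaphthalen-2-yl]-3-methyl-3,4-dihydroisoquinolin-1(2H)-one
Product: 26 tert-butyl (S)-6,8-dimethoxy-7-[8-methoxy-1-(methoxymethoxy)-6-methylnaphthalen-2-yl]-3-methyl-1-oxo-3,4-dihydroisoquinoline-2(1H)-carboxylate
Conditions: Boc2O, DMAP, Et3N, MeCN, rt → 40 °C
Reagents that add atoms: di-tert-butyl dicarbonate CC(C)(C)OC(=O)OC(=O)OC(C)(C)C
Why: DMAP-catalysed N-acylation with Boc2O converts the lactam into an imide-type N-acyl carbamate, which activates the ring carbonyl for nucleophilic addition.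

Step 13
Reactants: 26 tert-butyl (S)-6,8-dimethoxy-7-[8-methoxy-1-(methoxymethoxy)-6-methylnaphthalen-2-yl]-3-methyl-1-oxo-3,4-dihydroisoquinoline-2(1H)-carboxylate
Product: 27 tert-butyl N-[(S)-1-{2-acetyl-3,5-dimethoxy-4-[8-methoxy-1-(methoxymethoxy)-6-methylnaphthalen-2-yl]phenyl}propan-2-yl]carbamate
Conditions: MeMgBr (1.5 equiv), THF, −78 → 0 °C
Reagents that add atoms: methylmagnesium bromide C[Mg]Br
Why: Grignard addition to the ring carbonyl of the N-Boc lactam, which is more electrophilic and less shielded than the tert-butyl carbamate carbonyl, followed by ring-opening of the tetrahedral intermediate should give the aryl methyl ketone, whose two ortho substituents and ready enolisation disfavour a second addition.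

Step 14
Reactants: 27 tert-butyl N-[(S)-1-{2-acetyl-3,5-dimethoxy-4-[8-methoxy-1-(methoxymethoxy)-6-methylnaphthalen-2-yl]phenyl}propan-2-yl]carbamate
Product: 29 2-[(3S)-6,8-dimethoxy-1,3-dimethyl-3,4-dihydroisoquinolin-7-yl]-8-methoxy-6-methylnaphthalen-1-ol, via amino ketone 28 (not isolated)
Conditions: HCl (3 M in MeOH), rt → 40 °C; then aq. NaHCO3
Reagents that add atoms: none
Why: Acidolysis cleaves the Boc carbamate and the MOM acetal, and the freed primary amine condenses intramolecularly with the ketone (6-membered cyclic imine formation with loss of water), while C3, which is not adjacent to an enolisable carbonyl, keeps its (S) configuration.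

**Compound list**

1 | 2-methoxy-4-methylbenzoic acid | COc1cc(C)ccc1C(=O)O | starting material
2 | 2-methoxy-4-methylbenzoyl chloride | COc1cc(C)ccc1C(=O)Cl | intermediate
3 | N,N-diethyl-2-methoxy-4-methylbenzamide | CCN(CC)C(=O)c1ccc(C)cc1OC | intermediate
4 | allyl bromide (3-bromoprop-1-ene) | C=CCBr | starting material
5 | N,N-diethyl-2-lithio-6-methoxy-4-methylbenzamide | CCN(CC)C(=O)c1c([Li])cc(C)cc1OC | intermediate
6 | [2-(diethylcarbamoyl)-3-methoxy-5-methylphenyl]magnesium bromide | CCN(CC)C(=O)c1c([Mg]Br)cc(C)cc1OC | intermediate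
7 | 2-allyl-N,N-diethyl-6-methoxy-4-methylbenzamide | C=CCc1cc(C)cc(OC)c1C(=O)N(CC)CC | intermediate
8 | 8-methoxy-6-methylnaphthalen-1-ol | COc1cc(C)cc2cccc(O)c12 | intermediate
9 | 8-methoxy-1-(methoxymethoxy)-6-methylnaphthalene | COCOc1cccc2cc(C)cc(OC)c12 | intermediate
10 | 2-lithio-8-methoxy-1-(methoxymethoxy)-6-methylnaphthalene | COCOc1c([Li])ccc2cc(C)cc(OC)c12 | intermediate
11 | 2-[8-methoxy-1-(methoxymethoxy)-6-methylnaphthalen-2-yl]-4,4,5,5-tetramethyl-1,3,2-dioxaborolane | COCOc1c(B2OC(C)(C)C(C)(C)O2)ccc2cc(C)cc(OC)c12 | intermediate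
12 | (S)-3-{[(benzyloxy)carbonyl]amino}butanoic acid | C[C@H](NC(=O)OCc1ccccc1)CC(=O)O | starting material
13 | dimethyl 3-oxopentanedioate | COC(=O)CC(=O)CC(=O)OC | starting material
14 | benzyl [(S)-4-(imidazol-1-yl)-4-oxobutan-2-yl]carbamate | C[C@H](NC(=O)OCc1ccccc1)CC(=O)n1ccnc1 | intermediate
15 | dimethyl 2-[(S)-3-(Cbz-amino)butanoyl]-3-oxopentanedioate (C2 enolisable, unspecified) | COC(=O)CC(=O)C(C(=O)OC)C(=O)C[C@H](C)NC(=O)OCc1ccccc1 | intermediate
16 | methyl 6-[(S)-2-(Cbz-amino)propyl]-4-hydroxy-2-oxo-2H-pyran-5-carboxylate | COC(=O)C1=C(C[C@H](C)NC(=O)OCc2ccccc2)OC(=O)C=C1O | intermediate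
17 | methyl 6-[(S)-2-(Cbz-amino)propyl]-4-methoxy-2-oxo-2H-pyran-5-carboxylate | COC(=O)C1=C(C[C@H](C)NC(=O)OCc2ccccc2)OC(=O)C=C1OC | intermediate
18 | methyl 3-bromo-6-[(S)-2-(Cbz-amino)propyl]-4-methoxy-2-oxo-2H-pyran-5-carboxylate | COC(=O)C1=C(C[C@H](C)NC(=O)OCc2ccccc2)OC(=O)C(Br)=C1OC | intermediate
19 | methyl 6-[(S)-2-(Cbz-amino)propyl]-4-methoxy-3-[8-methoxy-1-(methoxymethoxy)-6-methylnaphthalen-2-yl]-2-oxo-2H-pyran-5-carboxylate | COC(=O)C1=C(C[C@H](C)NC(=O)OCc2ccccc2)OC(=O)C(c2ccc3cc(C)cc(OC)c3c2OCOC)=C1OC | intermediate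
20 | 1,1-dimethoxyethene | C=C(OC)OC | starting material
21 | methyl 1-[(S)-2-(Cbz-amino)propyl]-5,8,8-trimethoxy-4-[8-methoxy-1-(methoxymethoxy)-6-methylnaphthalen-2-yl]-3-oxo-2-oxabicyclo[2.2.2]oct-5-ene-6-carboxylate (bridgehead diastereomers, unspecified) | COC(=O)C1=C(OC)C2(c3ccc4cc(C)cc(OC)c4c3OCOC)C(=O)OC1(C[C@H](C)NC(=O)OCc5ccccc5)CC2(OC)OC | intermediate
22 | methyl 2-[(S)-2-(Cbz-amino)propyl]-4,4,6-trimethoxy-5-[8-methoxy-1-(methoxymethoxy)-6-methylnaphthalen-2-yl]cyclohexa-1,5-diene-1-carboxylate | COC(=O)C1=C(C[C@H](C)NC(=O)OCc2ccccc2)CC(OC)(OC)C(c2ccc3cc(C)cc(OC)c3c2OCOC)=C1OC | intermediate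
23 | methyl 6-[(S)-2-(Cbz-amino)propyl]-2,4-dimethoxy-3-[8-methoxy-1-(methoxymethoxy)-6-methylnaphthalen-2-yl]benzoate | COC(=O)c1c(C[C@H](C)NC(=O)OCc2ccccc2)cc(OC)c(-c2ccc3cc(C)cc(OC)c3c2OCOC)c1OC | intermediate
24 | methyl 6-[(S)-2-aminopropyl]-2,4-dimethoxy-3-[8-methoxy-1-(methoxymethoxy)-6-methylnaphthalen-2-yl]benzoate | COC(=O)c1c(C[C@H](C)N)cc(OC)c(-c2ccc3cc(C)cc(OC)c3c2OCOC)c1OC | intermediate
25 | (S)-6,8-dimethoxy-7-[8-methoxy-1-(methoxymethoxy)-6-methylnaphthalen-2-yl]-3-methyl-3,4-dihydroisoquinolin-1(2H)-one | O=C1N[C@@H](C)Cc2cc(OC)c(-c3ccc4cc(C)cc(OC)c4c3OCOC)c(OC)c21 | intermediate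
26 | tert-butyl (S)-6,8-dimethoxy-7-[8-methoxy-1-(methoxymethoxy)-6-methylnaphthalen-2-yl]-3-methyl-1-oxo-3,4-dihydroisoquinoline-2(1H)-carboxylate | O=C1N(C(=O)OC(C)(C)C)[C@@H](C)Cc2cc(OC)c(-c3ccc4cc(C)cc(OC)c4c3OCOC)c(OC)c21 | intermediate
27 | tert-butyl N-[(S)-1-{2-acetyl-3,5-dimethoxy-4-[8-methoxy-1-(methoxymethoxy)-6-methylnaphthalen-2-yl]phenyl}propan-2-yl]carbamate | CC(=O)c1c(C[C@H](C)NC(=O)OC(C)(C)C)cc(OC)c(-c2ccc3cc(C)cc(OC)c3c2OCOC)c1OC | intermediate
28 | 1-{6-[(S)-2-aminopropyl]-3-(1-hydroxy-8-methoxy-6-methylnaphthalen-2-yl)-2,4-dimethoxyphenyl}ethan-1-one | CC(=O)c1c(C[C@H](C)N)cc(OC)c(-c2ccc3cc(C)cc(OC)c3c2O)c1OC | intermediate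
29 | 2-[(3S)-6,8-dimethoxy-1,3-dimethyl-3,4-dihydroisoquinolin-7-yl]-8-methoxy-6-methylnaphthalen-1-ol | COc1cc2c(c(OC)c1-c1ccc3cc(C)cc(OC)c3c1O)C(C)=N[C@@H](C)C2 | target

**Step count and risks**

Total steps: 14. Longest linear sequence: 11 (steps 1–5, then 9–14); the pyrone branch (steps 6–8) joins at step 9.

Steps most likely to fail:

1. Step 10 (key cycloaddition). The diene may be too unreactive: the 4-methoxy donor raises its LUMO, and closure at C3 must build two adjacent fully substituted carbons beside the naphthyl group, so prolonged heating could consume the ketene acetal by oligomerisation before the adduct forms. Fallback, keeping the same pyrone-to-arene disconnection but moving the coupling behind it: the route sets out from bromopyrone 18, whose C3 substituent is small and inductively withdrawing. Heating 18 with 20 under the conditions of step 10 should give, through the bridged bromo lactone F1 and the bromo dimethoxycyclohexadiene F2, methyl 3-bromo-6-[(S)-2-(Cbz-amino)propyl]-2,4-dimethoxybenzoate F3. Suzuki–Miyaura coupling of F3 with boronate 11 (Pd(OAc)2, SPhos, K3PO4, toluene/H2O, 90 °C) would then give benzoate 23, where the route is rejoined.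

2. Step 9 (aryl–pyrone coupling). Transmetalation of the hindered ortho-alkoxy boronate may be slow, so that protodeboronation and base-induced opening of the pyrone lactone compete. Fallback, a palladium-free C-arylation of the pyrone as a 1,3-dicarbonyl-type nucleophile: the route sets out from 9 and 16. Lithiation of 9 as in step 5 (through 10) and quenching with Bu3SnCl would give tributyl[8-methoxy-1-(methoxymethoxy)-6-methylnaphthalen-2-yl]stannane F4. Tin–lead exchange with Pb(OAc)4 (Hg(OAc)2 cat., CHCl3) would give [8-methoxy-1-(methoxymethoxy)-6-methylnaphthalen-2-yl]lead triacetate F5. Reaction of F5 with hydroxypyrone 16 in CHCl3/pyridine at 60 °C should arylate C3 by ligand coupling, a process that tolerates ortho substituents, to give the 3-aryl-4-hydroxy-2-pyrone F6. O-Methylation of F6 with Me2SO4/K2CO3 as in step 7 returns to 19.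

3. Step 13 (Grignard opening). The reagent may attack the carbamate carbonyl, with loss of Boc and return to lactam 25, or may fail to add at the ring carbonyl flanked by the C8 methoxy group. Fallback through an imidate instead of an imide: the route sets out from lactam 25. O-Methylation with Me3OBF4 (CH2Cl2, 2,6-di-tert-butylpyridine) would give the lactim ether (S)-1,6,8-trimethoxy-7-[8-methoxy-1-(methoxymethoxy)-6-methylnaphthalen-2-yl]-3-methyl-3,4-dihydroisoquinoline F7. Addition of MeLi (THF, −78 → 0 °C; addition to the imidate and loss of methoxide) should give the MOM-protected cyclic imine (S)-6,8-dimethoxy-7-[8-methoxy-1-(methoxymethoxy)-6-methylnaphthalen-2-yl]-1,3-dimethyl-3,4-dihydroisoquinoline F8. Treatment of F8 with HCl in MeOH removes the MOM group and returns to target 29.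

**Further compounds**

F1 | step 10 | methyl 4-bromo-1-[(S)-2-(Cbz-amino)propyl]-5,8,8-trimethoxy-3-oxo-2-oxabicyclo[2.2.2]oct-5-ene-6-carboxylate | COC(=O)C1=C(OC)C2(Br)C(=O)OC1(C[C@H](C)NC(=O)OCc3ccccc3)CC2(OC)OC
F2 | step 10 | methyl 5-bromo-2-[(S)-2-(Cbz-amino)propyl]-4,4,6-trimethoxycyclohexa-1,5-diene-1-carboxylate | COC(=O)C1=C(C[C@H](C)NC(=O)OCc2ccccc2)CC(OC)(OC)C(Br)=C1OC
F3 | step 10 | methyl 3-bromo-6-[(S)-2-(Cbz-amino)propyl]-2,4-dimethoxybenzoate | COC(=O)c1c(C[C@H](C)NC(=O)OCc2ccccc2)cc(OC)c(Br)c1OC
F4 | step 9 | tributyl[8-methoxy-1-(methoxymethoxy)-6-methylnaphthalen-2-yl]stannane | CCCC[Sn](CCCC)(CCCC)c1ccc2cc(C)cc(OC)c2c1OCOC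
F5 | step 9 | [8-methoxy-1-(methoxymethoxy)-6-methylnaphthalen-2-yl]lead triacetate | CC(=O)O[Pb](OC(C)=O)(OC(C)=O)c1ccc2cc(C)cc(OC)c2c1OCOC
F6 | step 9 | methyl 6-[(S)-2-(Cbz-amino)propyl]-4-hydroxy-3-[8-methoxy-1-(methoxymethoxy)-6-methylnaphthalen-2-yl]-2-oxo-2H-pyran-5-carboxylate | COC(=O)C1=C(C[C@H](C)NC(=O)OCc2ccccc2)OC(=O)C(c2ccc3cc(C)cc(OC)c3c2OCOC)=C1O
F7 | step 13 | (S)-1,6,8-trimethoxy-7-[8-methoxy-1-(methoxymethoxy)-6-methylnaphthalen-2-yl]-3-methyl-3,4-dihydroisoquinoline | COC1=N[C@@H](C)Cc2cc(OC)c(-c3ccc4cc(C)cc(OC)c4c3OCOC)c(OC)c21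
F8 | step 13 | (S)-6,8-dimethoxy-7-[8-methoxy-1-(methoxymethoxy)-6-methylnaphthalen-2-yl]-1,3-dimethyl-3,4-dihydroisoquinoline | CC1=N[C@@H](C)Cc2cc(OC)c(-c3ccc4cc(C)cc(OC)c4c3OCOC)c(OC)c21
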